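Reckon a flask by its mean pace, not by its curve.

| setting | south | south-east | west | zeta | delta | theta | eta |
|---|---|---|---|---|---|---|---|
| X | 0.28 M | 0.44 M | 0.20 M | 0.20 M | 0.20 M | 0.20 M | 0.20 M |
| D | 0.20 M | 0.20 M | 0.10 M | 0.200 M | 0.200 M | 0.200 M | 0.200 M |
| temperature | 35 °C | 85 °C | 35 °C | 130 °C | 40 °C | 100 °C | 70 °C |
| remark | run made earlier | run made earlier | run made earlier |  |  |  |  |
| time |  |  |  | 1.0 h | 1.0 h | 1.0 h | 1.0 h |

| run | time / h | E / % |
|---|---|---|
| south | 12.0 | 21.1 |
| south | 30.0 | 35.1 |
| south | 60.0 | 48.1 |
| south | 96.0 | 53.3 |
| south-east | 1.00 | 21.3 |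
| south-east | 2.50 | 18.3 |
| south-east | 5.00 | 9.1 |
| south-east | 8.00 | 4.4 |
| west | 20.0 | 17.4 |
| west | 50.0 | 27.9 |
| west | 72.0 | 32.2 |
| west | 96.0 | 35.3 |

(scatter of a reading: 0.5 percentage points)

- in percentages every species weighs as the X in it: one L counts as two
- for E the G are counted in
- as a solid, counted per litre of solution: G
- the earlier runs were read with a standard deviation of 0.5 percentage points
- steps thought possible: X + D <-> E; X -> Z; 2 X -> L; X -> Q; G <-> E

- the flask with the highest amount of E, in percent of the X charged ("all alike" if they lie within 1.5 percentage points) (zeta / delta / theta / eta / all alike)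
- final E, as a percentage of the X charged, in zeta
- final E, as a percentage of the X charged, in delta
- final E, as a percentage of the X charged, in theta
- final E, as a percentage of the X charged, in eta

Define the mean pace κ as the E made per hour divided by mean X times mean D, an apparent second-order rate constant. South's first reading gives 0.0591 M of E, and with X and D each taken down by half that amount as their means, κ comes to 0.115 /M/h. West's first reading, with other charges, gives 0.115 /M/h, so at 35 °C one κ serves both first readings, reckoned with no loss of X.

South-east at 85 °C is rougher. Call its mean X half the charge, which is a guess, and κ reads 2.78 /M/h. Take ln κ as straight in temperature. Delta at 40 °C lies so near 35 °C that the guess enters to the power 0.100. So carry 0.159 /M/h, the mean pace in delta.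

Now run delta slowly. In the first instants X and D stand at their charges, so E forms at 0.00634 M/h. Through the middle, that start rate would make 0.00634 M in the hour, so the means lie 0.00317 M below the charges, and the mean pace gives 0.00614 M. Replacing the start by the mean moved the result by 3.15%, so in delta the curve costs little. At the end your reckoning stands at 3.07%. South's E was still rising at its last reading, where E/(X·D) reads 22.5 /M; put that reading in place of the equilibrium constant, and at the end of the hour the back step in delta is hardly any of the forward one.

The forecast named eta as richest, with 0.1% in zeta, 3.2% in delta, a little above this reckoning, 11% in theta and 19% in eta, holding of the south-east run that “E is following equilibrium with a dying X”.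

The flasks give eta as richest: 0% in zeta, 3.40% in delta, 9.71% in theta, 21.2% in eta.

    X + D ⇌ E (K = 10.0 /M, k = 0.0270 /M/min, Ea = 66.0 kJ/mol, ΔH = −35.0 kJ/mol)
    X → Z (k = 0.00230 /min, Ea = 106 kJ/mol)
    2 X → L (k = 0.00100 /M/min, Ea = 103 kJ/mol)
    X → Q (k = 2.80 × 10⁻⁵ /min, Ea = 114 kJ/mol)
    G ⇌ E, rate k5*(cs5 - [E]) while solid is left; crystals form when [E] > cs5 (solubility = 0.0750 M, k = 1.50 /min)
    (constants at 70 °C)

In delta, X + D to E ran through the hour: E stood at 1.73% after 0.500 h and 3.40% after 1.00 h, with Z at 0.385% and X still 96.1%. The carried pace with delta's amounts at 0.500 h gives 3.05%, which is 0.35 percentage points under the flask. With all amounts held, eta's E has moved by 5 points at a time of 0.674 h or 1.45 h. Stretched to eta, the pace becomes 1.07 /M/h, and with eta's X 79.9% and D 87.1% at 0.500 h it gives 14.9%, where eta holds 21.2%.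

The earlier runs and the new flask are calculated from invented constants; scatter was added.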